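**Strategy.** The route rests on opening ring B between C6 and C7 (labdane numbering). The target's C7–C8(=C17) unit is read as a 2-substituted allylsilane and C6 as the β-carbon of a ring A enone (C4=O, C5=C6). An intramolecular Hosomi–Sakurai conjugate addition therefore closes ring B, creates the exocyclic C8=C17 methylene in the same operation and leaves a C4 ketone that later carries the quaternary C4 (C18, C19). The precursor is a ring A α-methylene ketone bearing the allylsilane on C9; its C10 and C9 centres come from a chirality-transferring Ireland–Claisen rearrangement of a CBS-derived cyclohexenyl ester, and C13 is bought as (R)-linalool.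

Key step: step 12

Remark: labdane numbering (C1–C20) is used for every compound; ring A is C1–C5/C10, ring B is C5–C10; TBS = tert-butyldimethylsilyl. Compounds 1, 3 and 25 are assumed to be purchased.

Step 1
Reactants: 1 2,3-dimethylcyclohex-2-en-1-one
Product: 2 (R)-2,3-dimethylcyclohex-2-en-1-ol
Conditions: (S)-2-methyl-CBS-oxazaborolidine (10 mol%), BH3·SMe2, THF, −20 °C
Reagents that add atoms: none
Why: Corey–Bakshi–Shibata reduction in which the α-methylated alkenyl arm acts as the large group, so hydride should add to one carbonyl face and set the C4 carbinol centre (R), the centre that later relays chirality to C10.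

Step 2
Reactants: 3 (R)-linalool
Product: 4 (R)-linalool TBS ether
Conditions: TBSOTf, 2,6-lutidine, CH2Cl2, 0 °C
Reagents that add atoms: tert-butyldimethylsilyl triflate CC(C)(C)[Si](C)(C)OS(=O)(=O)C(F)(F)F
Why: Silylation with a silyl triflate and a hindered base protects the tertiary allylic alcohol, and the purchased C13 centre (R) is not involved.

Step 3
Reactants: 4 (R)-linalool TBS ether
Product: 5 (4R)-4-(TBS-oxy)-4-methylhex-5-enal
Conditions: O3, pyridine, CH2Cl2, −78 °C (indicator end point); then PPh3
Reagents that add atoms: ozone [O-][O+]=O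
Why: Ozonolysis should cleave the electron-rich trisubstituted alkene much faster than the vinyl group beside the silyloxy-bearing quaternary carbon, giving the aldehyde whose carbonyl carbon becomes C8 and leaving C13 untouched.

Step 4
Reactants: 5 (4R)-4-(TBS-oxy)-4-methylhex-5-enal
Product: 6 (4R)-4-(TBS-oxy)-4-methylhex-5-enoic acid
Conditions: NaClO2, NaH2PO4, 2-methylbut-2-ene, tBuOH/H2O, 0 °C → rt
Reagents that add atoms: sodium chlorite [Na+].[O-]Cl=O
Why: Pinnick oxidation converts the aldehyde into the acid under buffered conditions in which the scavenger protects the vinyl group and the silyl ether survives.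

Step 5
Reactants: 6 (4R)-4-(TBS-oxy)-4-methylhex-5-enoic acid
Product: 7 (5R)-1-diazo-5-(TBS-oxy)-5-methylhept-6-en-2-one
Conditions: iBuOCOCl, Et3N, THF, −15 °C; then CH2N2, Et2O, 0 °C → rt
Reagents that add atoms: diazomethane C=[N+]=[N-]
Why: Acylation of diazomethane by the mixed carbonic anhydride (first half of an Arndt–Eistert homologation) gives the diazoketone whose diazo carbon becomes C9.

Step 6
Reactants: 7 (5R)-1-diazo-5-(TBS-oxy)-5-methylhept-6-en-2-one; 2 (R)-2,3-dimethylcyclohex-2-en-1-ol
Product: 9 (1R)-2,3-dimethylcyclohex-2-en-1-yl (5R)-5-(TBS-oxy)-5-methylhept-6-enoate, via ketene 8 (not isolated)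
Conditions: PhCO2Ag (10 mol%), Et3N, THF, rt, dark
Reagents that add atoms: none
Why: Silver-catalysed Wolff rearrangement to ketene 8 and its capture by the secondary allylic alcohol complete the one-carbon homologation and join the two fragments as the ester without touching the C4–O or C13 centres.

Step 7
Reactants: 9 (1R)-2,3-dimethylcyclohex-2-en-1-yl (5R)-5-(TBS-oxy)-5-methylhept-6-enoate
Product: 12 (2R,5R)-5-(TBS-oxy)-2-[(1R)-1,2-dimethylcyclohex-2-en-1-yl]-5-methylhept-6-enoic acid, via silyl ketene acetal 10 (not isolated), via trimethylsilyl ester 11 (not isolated)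
Conditions: LDA, THF, −78 °C; Me3SiCl; −78 → 60 °C; then 1 M HCl
Reagents that add atoms: none
Why: Ireland–Claisen rearrangement in which LDA in THF should give the silyl ketene acetal with the C11 chain cis to the allylic oxygen, the C9–C10 bond forms suprafacially on the face that carried the C4–O bond so that the CBS-derived centre fixes the quaternary C10, and the chair-like array (a boat would push the C11 chain over ring A) sets C9, while the C4 centre is spent as the C4=C5 alkene.

Step 8
Reactants: 12 (2R,5R)-5-(TBS-oxy)-2-[(1R)-1,2-dimethylcyclohex-2-en-1-yl]-5-methylhept-6-enoic acid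
Product: 13 methyl ester of 12
Conditions: MeI, K2CO3, DMF, rt
Reagents that add atoms: iodomethane CI
Why: Carboxylate O-alkylation gives the methyl ester needed for the later organometallic double addition, and the base is too weak to epimerise C9.

Step 9
Reactants: 13 methyl ester of 12
Product: 15 methyl (2R,5R)-5-(TBS-oxy)-2-[(1R,3RS)-3-hydroxy-1-methyl-2-methylidenecyclohexyl]-5-methylhept-6-enoate, via allylic hydroperoxide 14 (not isolated)
Conditions: O2, tetraphenylporphyrin (cat.), hν, CH2Cl2, 0 °C; then PPh3
Reagents that add atoms: dioxygen O=O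
Why: Schenck ene reaction of singlet oxygen with the only trisubstituted alkene, in which oxygen should bond to the less hindered C4 and take hydrogen from the C6 methyl geminal to the bulky quaternary C10, so the double bond moves to C5=C6 and oxygen returns to C4 as an epimer mixture that is erased in step 11.

Step 10
Reactants: 15 methyl (2R,5R)-5-(TBS-oxy)-2-[(1R,3RS)-3-hydroxy-1-methyl-2-methylidenecyclohexyl]-5-methylhept-6-enoate
Product: 17 allylsilane in which the CO2Me group of 15 is replaced by a 3-(trimethylsilyl)prop-1-en-2-yl group, via bis(silylmethyl) carbinol 16 (not isolated)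
Conditions: Me3SiCH2MgCl, CeCl3, THF, −78 °C → rt; then SiO2, CH2Cl2
Reagents that add atoms: (trimethylsilyl)methylmagnesium chloride C[Si](C)(C)C[Mg]Cl
Why: Cerium-mediated double addition of the silylmethyl Grignard reagent to the ester followed by Peterson elimination of carbinol 16 turns C8 into a 2-substituted allylsilane that carries both C7 and C17, with no stereocentre changed.

Step 11
Reactants: 17 allylsilane (C4 alcohol)
Product: 18 α-methylene ketone (C4=O, C5=C6) carrying the allylsilane on C9
Conditions: Dess–Martin periodinane, pyridine, CH2Cl2, 0 °C → rt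
Reagents that add atoms: none
Why: Dess–Martin oxidation of the allylic C4 alcohol gives the α-methylene ketone and erases the C4 centre under non-acidic conditions that spare the allylsilane and the silyl ether.

Step 12
Reactants: 18 α-methylene ketone carrying the allylsilane on C9
Product: 20 (13R)-13-(TBS-oxy)-18,19-dinorlabda-8(17),14-dien-4-one (5α-H, 9α-H, 10β-methyl), via aluminium enolate 19 (not isolated)
Conditions: EtAlCl2, toluene, −78 → −40 °C; aq. NaHCO3
Reagents that add atoms: none
Why: EtAlCl2 activates the C4 ketone, the terminal allylsilane carbon (C7) attacks the unsubstituted enone terminus C6, and the β-silyl cation at C8 loses Me3SiCl to chloride, which unveils the C8=C17 methylene and leaves aluminium enolate 19; this is an intramolecular Hosomi–Sakurai conjugate addition, the closest known type being Lewis-acid-mediated allylsilane–enone cyclisations to methylenecyclohexanes. Ring B closes in a 6-endo-trig mode with respect to the C5=C6 bond, through a chair-like array with the C9 side chain equatorial. The only new stereocentre, C5, is set when the enolate is protonated at work-up from the α face, anti to the axial C10 methyl, giving the trans ring fusion, which should also be the more stable one because C4 and C8 are both trigonal. The step needs 1,4- over 1,2-addition and reaction through the γ-carbon of the silane: the enone terminus is an unhindered CH2, 1,2-attack at C4 would have to build a bridged bicyclo[3.3.1] skeleton, and the silicon β-effect fixes both the nucleophilic carbon and the position of the new double bond. C9 and C10 are not touched, and the tertiary allylic silyl ether should survive at low temperature.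

Step 13
Reactants: 20 (13R)-13-(TBS-oxy)-18,19-dinorlabda-8(17),14-dien-4-one
Product: 22 (13R)-13-(TBS-oxy)-18-norlabda-8(17),14-dien-19-al (C4 epimers), via enol ether 21 (not isolated)
Conditions: Ph3P(CH2OMe)Cl, KOtBu, THF, 0 °C → rt; then TsOH·H2O, acetone/H2O, rt
Reagents that add atoms: (methoxymethyl)triphenylphosphonium chloride COC[P+](c1ccccc1)(c1ccccc1)c1ccccc1.[Cl-]; water O
Why: Wittig methoxymethylenation of the C4 ketone and mild hydrolysis of the enol ether add the future C19, the C4 centre of 22 forms as a mixture that the next step erases, and C5 is no longer enolisable once the ketone is gone.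

Step 14
Reactants: 22 (13R)-13-(TBS-oxy)-18-norlabda-8(17),14-dien-19-al
Product: 23 (13R)-13-(TBS-oxy)labda-8(17),14-dien-19-al (4α-methyl, 4β-formyl)
Conditions: KOtBu, MeI, THF/tBuOH, 0 °C → rt
Reagents that add atoms: iodomethane CI
Why: Alkylation of the exocyclic C4 enolate of the aldehyde with MeI from the α face, anti to the axial C10 methyl, should place the new methyl (C18) equatorial and the formyl group (C19) axial, which sets the quaternary C4 as in the target.

Step 15
Reactants: 23 (13R)-13-(TBS-oxy)labda-8(17),14-dien-19-al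
Product: 24 (13R)-13-(TBS-oxy)labda-8(17),14-dien-19-ol
Conditions: NaBH4, MeOH, 0 °C
Reagents that add atoms: none
Why: Hydride reduction of the hindered axial aldehyde gives the neopentyl C19 alcohol without creating a stereocentre.

Step 16
Reactants: 24 (13R)-13-(TBS-oxy)labda-8(17),14-dien-19-ol; 25 (E)-2-methylbut-2-enoyl chloride (tigloyl chloride)
Product: 26 (13R)-13-(TBS-oxy)labda-8(17),14-dien-19-yl (E)-2-methylbut-2-enoate
Conditions: DMAP, pyridine, CH2Cl2, 0 → 40 °C
Reagents that add atoms: none
Why: DMAP-catalysed acylation of the only free hydroxyl with the (E)-acid chloride gives the tiglate, the tertiary C13 oxygen being silylated and the stable (E)-geometry being retained.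

Step 17
Reactants: 26 (13R)-13-(TBS-oxy)labda-8(17),14-dien-19-yl (E)-2-methylbut-2-enoate
Product: 27 (13R)-13-hydroxylabda-8(17),14-dien-19-yl (E)-2-methylbut-2-enoate (target)
Conditions: TBAF, AcOH, THF, 50 °C
Reagents that add atoms: none
Why: Fluoride-induced cleavage of the tertiary silyl ether frees the C13 alcohol under buffered, non-acidic conditions that should spare the hindered neopentyl ester, the exocyclic alkene and the ionisable tertiary allylic alcohol.

**Compound list**

1 | 2,3-dimethylcyclohex-2-en-1-one | CC1=C(C)C(=O)CCC1 | starting material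
2 | (R)-2,3-dimethylcyclohex-2-en-1-ol | CC1=C(C)[C@H](O)CCC1 | intermediate
3 | (R)-linalool, (3R)-3,7-dimethylocta-1,6-dien-3-ol | C=C[C@](C)(O)CCC=C(C)C | starting material
4 | (R)-linalool TBS ether | C=C[C@](C)(O[Si](C)(C)C(C)(C)C)CCC=C(C)C | intermediate
5 | (4R)-4-(TBS-oxy)-4-methylhex-5-enal | C=C[C@](C)(O[Si](C)(C)C(C)(C)C)CCC=O | intermediate
6 | (4R)-4-(TBS-oxy)-4-methylhex-5-enoic acid | C=C[C@](C)(O[Si](C)(C)C(C)(C)C)CCC(=O)O | intermediate
7 | (5R)-1-diazo-5-(TBS-oxy)-5-methylhept-6-en-2-one | C=C[C@](C)(O[Si](C)(C)C(C)(C)C)CCC(=O)C=[N+]=[N-] | intermediate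
8 | (5R)-5-(TBS-oxy)-5-methylhepta-1,6-dien-1-one (ketene) | C=C[C@](C)(O[Si](C)(C)C(C)(C)C)CCC=C=O | intermediate (not isolated)
9 | (1R)-2,3-dimethylcyclohex-2-en-1-yl (5R)-5-(TBS-oxy)-5-methylhept-6-enoate | C=C[C@](C)(O[Si](C)(C)C(C)(C)C)CCCC(=O)O[C@@H]1CCCC(C)=C1C | intermediate
10 | (E)-trimethylsilyl ketene acetal of 9 (C11 chain cis to the allylic oxygen) | C=C[C@](C)(O[Si](C)(C)C(C)(C)C)CC/C=C(/O[Si](C)(C)C)O[C@@H]1CCCC(C)=C1C | intermediate (not isolated)
11 | trimethylsilyl ester of 12 | C=C[C@](C)(O[Si](C)(C)C(C)(C)C)CC[C@@H](C(=O)O[Si](C)(C)C)[C@@]1(C)CCCC=C1C | intermediate (not isolated)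
12 | (2R,5R)-5-(TBS-oxy)-2-[(1R)-1,2-dimethylcyclohex-2-en-1-yl]-5-methylhept-6-enoic acid | C=C[C@](C)(O[Si](C)(C)C(C)(C)C)CC[C@@H](C(=O)O)[C@@]1(C)CCCC=C1C | intermediate
13 | methyl (2R,5R)-5-(TBS-oxy)-2-[(1R)-1,2-dimethylcyclohex-2-en-1-yl]-5-methylhept-6-enoate | C=C[C@](C)(O[Si](C)(C)C(C)(C)C)CC[C@@H](C(=O)OC)[C@@]1(C)CCCC=C1C | intermediate
14 | methyl (2R,5R)-5-(TBS-oxy)-2-[(1R,3RS)-3-hydroperoxy-1-methyl-2-methylidenecyclohexyl]-5-methylhept-6-enoate | C=C[C@](C)(O[Si](C)(C)C(C)(C)C)CC[C@@H](C(=O)OC)[C@@]1(C)CCCC(OO)C1=C | intermediate (not isolated)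
15 | methyl (2R,5R)-5-(TBS-oxy)-2-[(1R,3RS)-3-hydroxy-1-methyl-2-methylidenecyclohexyl]-5-methylhept-6-enoate | C=C[C@](C)(O[Si](C)(C)C(C)(C)C)CC[C@@H](C(=O)OC)[C@@]1(C)CCCC(O)C1=C | intermediate
16 | tertiary carbinol from 15: C8 carries OH and two CH2SiMe3 groups; C9, C10, C13 as in 15 | C=C[C@](C)(O[Si](C)(C)C(C)(C)C)CC[C@@H](C(O)(C[Si](C)(C)C)C[Si](C)(C)C)[C@@]1(C)CCCC(O)C1=C | intermediate (not isolated)
17 | allylsilane: C8 is C(=CH2)CH2SiMe3; ring A is 3-hydroxy-1-methyl-2-methylidenecyclohexyl (C4 epimers); C9, C10, C13 as in 15 | C=C[C@](C)(O[Si](C)(C)C(C)(C)C)CC[C@@H](C(=C)C[Si](C)(C)C)[C@@]1(C)CCCC(O)C1=C | intermediate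
18 | α-methylene ketone: as 17 with C4=O | C=C[C@](C)(O[Si](C)(C)C(C)(C)C)CC[C@@H](C(=C)C[Si](C)(C)C)[C@@]1(C)CCCC(=O)C1=C | intermediate
19 | chloro(ethyl)aluminium C4(5)-enolate of 20 | C=C[C@](C)(O[Si](C)(C)C(C)(C)C)CC[C@H]1C(=C)CCC2=C(O[Al](Cl)CC)CCC[C@]12C | intermediate (not isolated)
20 | (13R)-13-(TBS-oxy)-18,19-dinorlabda-8(17),14-dien-4-one (5α-H, 9α-H, 10β-CH3) | C=C[C@](C)(O[Si](C)(C)C(C)(C)C)CC[C@H]1C(=C)CC[C@H]2C(=O)CCC[C@]12C | intermediate
21 | (13R)-19-methoxy-13-(TBS-oxy)-18-norlabda-4(19),8(17),14-triene (E/Z mixture) | C=C[C@](C)(O[Si](C)(C)C(C)(C)C)CC[C@H]1C(=C)CC[C@H]2C(=COC)CCC[C@]12C | intermediate (not isolated)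
22 | (13R)-13-(TBS-oxy)-18-norlabda-8(17),14-dien-19-al (C4 epimers) | C=C[C@](C)(O[Si](C)(C)C(C)(C)C)CC[C@H]1C(=C)CC[C@H]2C(C=O)CCC[C@]12C | intermediate
23 | (13R)-13-(TBS-oxy)labda-8(17),14-dien-19-al (4α-CH3, 4β-CHO) | C=C[C@](C)(O[Si](C)(C)C(C)(C)C)CC[C@H]1C(=C)CC[C@H]2[C@@](C)(C=O)CCC[C@]12C | intermediate
24 | (13R)-13-(TBS-oxy)labda-8(17),14-dien-19-ol | C=C[C@](C)(O[Si](C)(C)C(C)(C)C)CC[C@H]1C(=C)CC[C@H]2[C@@](C)(CO)CCC[C@]12C | intermediate
25 | (E)-2-methylbut-2-enoyl chloride (tigloyl chloride) | ClC(=O)/C(C)=C/C | starting material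
26 | (13R)-13-(TBS-oxy)labda-8(17),14-dien-19-yl (E)-2-methylbut-2-enoate | C=C[C@](C)(O[Si](C)(C)C(C)(C)C)CC[C@H]1C(=C)CC[C@H]2[C@@](C)(COC(=O)/C(C)=C/C)CCC[C@]12C | intermediate
27 | (4S,5R,9S,10R,13R)-13-hydroxylabda-8(17),14-dien-19-yl (E)-2-methylbut-2-enoate | C=C[C@](C)(O)CC[C@H]1C(=C)CC[C@H]2[C@@](C)(COC(=O)/C(C)=C/C)CCC[C@]12C | target

**Count.** Total: 17 steps. Longest linear sequence: 16 steps (steps 2–17, from (R)-linalool).

**Steps most likely to fail, with fallbacks**

Step 7. The rearrangement may pass partly through the boat-like array, or the enolate may form with poor geometry, which would erode the configuration at C9; this centre cannot be corrected once C8 is an alkene. The fallback accepts 12 as a mixture of C9 epimers and keeps C8 as a ketone so that C9 stays epimerisable. It sets out from 12: MeLi (Et2O, 0 °C) should give the methyl ketone F1. Singlet-oxygen ene reaction and PPh3 reduction as in step 9 give the allylic alcohol F2. Kinetic enolisation at the methyl group (LDA, Me3SiCl, −78 °C) followed by NBS gives the bromomethyl ketone F3. Bu3SnH/AIBN (benzene, 80 °C, slow addition) closes ring B by 6-endo cyclisation of the α-keto radical at C7 onto C6, with hydrogen transfer to C5 from the α face, giving the decalone F4. Ph3P=CH2 with excess KOtBu (toluene, 80 °C) equilibrates C9 to the equatorial side chain through the C8 enolate and methylenates C8, giving the dienol F5. Dess–Martin oxidation of the C4 alcohol then returns to the route at 20.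

Step 10. Double addition to the hindered, α-branched ester may stall at the ketone stage through enolisation, or the allylsilane may be protodesilylated during the Peterson elimination. The fallback sets out from 15 and builds the allylsilane in two separate events: Me3SiCH2Li (pentane/THF, −78 → 0 °C) is used for a deliberate single addition, the adduct being enolised and so shielded from a second addition, to give the β-ketosilane F6. Salt-free Ph3P=CH2 (THF, 0 °C) then methylenates the ketone and returns to the route at 17.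

Step 12. The Lewis acid may ionise the tertiary allylic silyl ether or protodesilylate the allylsilane, and the α-methylene ketone may oligomerise before it cyclises. The fallback forms the same bond in the radical manifold, without a Lewis acid, and sets out from 17: NBS (CH2Cl2, propylene oxide, −78 °C) effects bromodesilylation with allyl shift to give the allylic bromide F7. Dess–Martin oxidation gives the bromo enone F8. Bu3SnH/AIBN (benzene, 80 °C, slow addition) generates the symmetrical 2-substituted allyl radical, which adds through C7 to the enone terminus C6 (6-endo); the α-keto radical at C5 then takes hydrogen from the stannane, returning to the route at 20.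

**Further compounds**

F1 | step 7 | (3RS,6R)-6-(TBS-oxy)-3-[(1R)-1,2-dimethylcyclohex-2-en-1-yl]-6-methyloct-7-en-2-one | C=C[C@](C)(O[Si](C)(C)C(C)(C)C)CCC(C(C)=O)[C@@]1(C)CCCC=C1C
F2 | step 7 | (3RS,6R)-6-(TBS-oxy)-3-[(1R,3RS)-3-hydroxy-1-methyl-2-methylidenecyclohexyl]-6-methyloct-7-en-2-one | C=C[C@](C)(O[Si](C)(C)C(C)(C)C)CCC(C(C)=O)[C@@]1(C)CCCC(O)C1=C
F3 | step 7 | 1-bromo derivative of F2 (bromomethyl ketone) | C=C[C@](C)(O[Si](C)(C)C(C)(C)C)CCC(C(=O)CBr)[C@@]1(C)CCCC(O)C1=C
F4 | step 7 | (13R)-13-(TBS-oxy)-4-hydroxy-17,18,19-trinorlabd-14-en-8-one (5α-H; C4 and C9 epimers) | C=C[C@](C)(O[Si](C)(C)C(C)(C)C)CCC1C(=O)CC[C@H]2C(O)CCC[C@]12C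
F5 | step 7 | (13R)-13-(TBS-oxy)-18,19-dinorlabda-8(17),14-dien-4-ol (5α-H, 9α-H; C4 epimers) | C=C[C@](C)(O[Si](C)(C)C(C)(C)C)CC[C@H]1C(=C)CC[C@H]2C(O)CCC[C@]12C
F6 | step 10 | β-ketosilane: as 17 with C8 as C(=O)CH2SiMe3 | C=C[C@](C)(O[Si](C)(C)C(C)(C)C)CC[C@@H](C(=O)C[Si](C)(C)C)[C@@]1(C)CCCC(O)C1=C
F7 | step 12 | allylic bromide: as 17 with C8 as C(=CH2)CH2Br | C=C[C@](C)(O[Si](C)(C)C(C)(C)C)CC[C@@H](C(=C)CBr)[C@@]1(C)CCCC(O)C1=C
F8 | step 12 | bromo enone: as F7 with C4=O | C=C[C@](C)(O[Si](C)(C)C(C)(C)C)CC[C@@H](C(=C)CBr)[C@@]1(C)CCCC(=O)C1=C
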